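The trap in this flask was to see more Z charged than Q and expect each Q to end as X.

    Q + Z → Q.Z (k1 = 0.0014 M⁻¹ s⁻¹)
    2 Z → Z2 (k2 = 8.5 × 10⁻⁴ M⁻¹ s⁻¹)
    Q + Q.Z → Q.Q.Z (k3 = 0.0019 M⁻¹ s⁻¹)
    Q.Z → X (k4 = 9.1 × 10⁻⁵ s⁻¹)

Q 0.11 M; Z 0.121 M; time 15 d

- percentages count the Q that a species holds: one Q.Q.Z counts as two
- a doubled species enters its step squared and goes two at a time
- the reaction counts as stopped when no species that holds the Q changes by six tenths of a point or more over the second half of the time
- run time (flask): 15 d

1. the state of affairs at 15 d: stopped, and by what, or still going (Z has run out first / all of Q has reacted / it is still moving)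
2. share of the Q used up at 15 d
3. X at 15 d, in percent of the Q charged

I built the flask up by hand, turning constants into times at the charged amounts. With the first step and ring closure alone, Q had a half-life of 1.1 h by the first step at the charged amounts, short against 15 d, and Z stood at 1.10 equivalents, so in that reckoning each Q ended as one X.

Then I let Z react with itself. At the start, Q took Z at 0.75 of the rate at which Z took itself, which gave the step to Q.Z a start share of 42.8% of the Z used. Held steady, that share reckoned to 0.0518 M of Q.Z, less than the Q charged, so I took Z as the limiting reagent.

Last came capture of Q.Z by Q, with a half-life of 0.92 h at the charge against 0.088 d for ring closure. This race turns on the crossover amount of Q, the ring-closure constant over the capture constant, at which both run equally fast: 0.0479 M. The charge stood at 2.30 times that amount, which at the start left ring closure 30.3% of the Q.Z being used. Keeping that start share, I reckoned 79.9% conversion and 14.3% X, knowing that falling Q would raise the ring's share.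

The forecast said Z has run out first, with conversion 87% (82% to 92%) and X 32% (28% to 37%), reasoning “capture favoured early and ring closure late as Q falls”. Its conversion and its X both stood above mine.

The simulation said Z has run out first, with Z at 0% of its charge, conversion 86.8% and X 31.3%.

In this flask Q fell from 0.11 M to 0.0145 M, below the crossover amount, and the 0.0344 M of X exceeded the 0.0305 M of Q.Q.Z. The neighbour flask charged with 0.066 M of Q began at 1.38 times the crossover amount, which reckons to a start share for ring closure of 42.1%. It reached 93.8% conversion and 49.0% X, above the forecast's top marks of 92% and 37% for the first flask. In that neighbour flask X held most of the Q, 49.0% against 44.8% in Q.Q.Z.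

The rate constants were chosen freely.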